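Numbering used throughout: tetralin numbering. C1 carries the 4-hydroxy-3-methoxyphenyl (guaiacyl) ring, C2 and C3 carry C9 and C10, C4 is the benzylic CH2. Ring A is C4a, C5 (OMe), C6 (OMe), C7 (OH), C8 (H), C8a; ring B is C1–C4 with C4a and C8a. In the open-chain cinnamates, "α-carbon" means the carbon next to the ester carbonyl.

## The problem

Compound 14 is a 1-aryltetralin in which aromatic ring A is fused to carbocyclic ring B. Ring B carries three contiguous stereocentres, C1 (R, guaiacyl), C2 (S, CH2OH) and C3 (S, CH2OH), all trans and therefore all equatorial. C1 is a diaryl methine that base cannot epimerise, whereas C2 and C3 become epimerisable once C9 and C10 are at the ester oxidation level. A synthesis therefore has to fix only C1 in the absolute sense and can let thermodynamics set C2 and C3 from it. Ring A is pentasubstituted (5,6-dimethoxy, 7-hydroxy, C8 free), so the bond from C1 must reach C8a and no other ring position; the two aryl units differ, so any dimerisation-type route must be a cross-coupling. Two free phenols on electron-rich rings and a doubly benzylic C1–H para to a phenol mean that late intermediates must be kept away from strong oxidants, strong acid (ionisation at C1 through a quinone methide) and air under basic conditions. The enabling feature is that C7-OH is para to C4a and the guaiacyl OH is para to C1. The skeleton is thus two 4-hydroxycinnamyl units joined at C2–C3, with C8a of ring A (para to the C6 methoxy group) bonded to the benzylic carbon of the other unit. This is the connectivity that phenol oxidation, radical coupling and quinone methide cyclisation produce.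

## Retrosynthesis

**14 ⇒ 13.** The two primary alcohol C–O bonds are traced back to the methyl esters of 13. This cut is preferred over a lactone or a protected diol because only at the diester level are C2 and C3 epimerisable and the trans,trans arrangement the thermodynamic one. 13 is no smaller than 14, but of its three stereocentres only C1 has to be delivered by earlier steps. The forward step is a LiAlH4 reduction that must tolerate two free phenols.

**13 ⇒ 12.** The two methyl ester bonds are exchanged for the two ester bonds to anti-pentane-2,4-diol 1, giving the bridged tetralin 12 (nine-membered dilactone across C9 and C10). C3 may have either configuration in 12. The forward step asks methoxide to do two things at once: release the diol and equilibrate C2 and C3 to the all-equatorial diester.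

**12 ⇒ 11.** The C3–H and C4–H bonds and the C–H bond at the guaiacyl 5-position are removed, which leads to the bridged 1,2-dihydronaphthalene 11 with a C3=C4 bond and a bromine atom ortho to the guaiacyl hydroxyl. Saturation is placed before tether removal because base on a 1-aryl-1,2-dihydronaphthalene-2,3-diester can move the double bond into the C1–C2 or C2–C3 position and erase C2 or C1. One hydrogenation is asked to saturate the alkene and to remove bromine.

**11 ⇒ 8.** The key disconnection cuts C2–C3 and C1–C8a. This leads to the mixed diester 8, in which a 5-bromoferulate and a 4-hydroxy-2,3-dimethoxycinnamate are held on the two oxygens of diol 1. The cut is preferred over the neighbouring ones (C4–C4a, C1–C2 with C3–C4, or C1–C8a with C4–C4a) for three reasons: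

- it removes ring B, two skeletal bonds and both stereocentres of 11 in one step;
- it needs no protecting group;
- it reduces the problem to two cinnamates.

The forward reaction must give four selectivities, each tied to a design element:

- *Cross- over homo-coupling:* the tether and high dilution.
- *α,α-Coupling over coupling at a ring carbon:* the bromine atom closes the free ring position next to the guaiacyl hydroxyl, and the three-carbon tether makes α,α-coupling a nine-membered closure where the alternative would be a 13-membered ansa ring.
- *Ring A as the nucleophile of the ring closure:* bromine deactivates the guaiacyl ring and activates its quinone methide, and the C5 methoxy group hinders the ring A quinone methide.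
- *Absolute configuration at C1:* the chiral tether acts through C2. The tether stays in 11, so a minor diastereomer can be separated.

**8 ⇒ 5 + 2 + 6.** The ester C–O bond at the second diol oxygen and the Cα=Cβ bond of the ring A cinnamate are cut. This gives the mono-ester 5, Meldrum's acid 2 and 4-hydroxy-2,3-dimethoxybenzaldehyde 6, by way of the malonic half-ester 7. Cutting the olefin rather than only the ester C–O bond avoids a preformed cinnamic acid and with it any phenol protection, because a Knoevenagel–Doebner condensation tolerates free 4-hydroxybenzaldehydes. The forward step must acylate the secondary alcohol of 5 in the presence of its hindered phenol.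

**5 ⇒ 1 + 2 + 3.** The same two bonds are cut on the other side, giving diol 1, Meldrum's acid 2 and 5-bromovanillin 3, by way of the half-ester 4. The two hydroxyl groups of 1 are homotopic, so mono-functionalisation needs only an excess of the diol. The brominated unit is attached first because its phenol, flanked by bromine and methoxy, interferes least in the second acylation.

## Roads not taken

**Alternative 1:** The cut is C4–C4a. In the forward step the open-chain oxetane A2 is treated with Sc(OTf)3; C1 and C2 are already set in A2 and C3 is the prochiral 3-position of the oxetane. C4a of ring A opens one of the two oxetane CH2 groups (6-exo-tet), ring B closes, and the other CH2 becomes the free C10 hydroxyl of A1.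

- *Merits:* every C–C bond is made by polar, regiochemically predictable chemistry; the oxidation level is already that of the target; C9 and C10 emerge differentiated.
- *Weak points:* A2 needs its own enantioselective synthesis of the C1/C2 diaryl-methine diad. The attacking carbon C4a lies next to the C5 methoxy group, so a bromine atom at C8 is needed to stop closure at the other ortho position. The choice between the two oxetane CH2 groups, which sets C3, rests on remote control from C2. Two benzyl ethers, a silyl ether and the bromine must be removed afterwards.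
- *Comparison:* this road is better in the predictability of each bond formation and in having C1 secured before the ring closes. The chosen plan sets against it a six-step sequence without protecting groups, in which ring B, two bonds and two stereocentres arise in one step from purchasable aldehydes.

**Alternative 2:** The cuts are C1–C8a and C4–C4a. CsF releases the aryne of ring A from the silyl triflate A5, and the aryne inserts into the C(=O)–C(aryl) bond of cyclobutanone A4. This expands the four-membered ring into ring B of the C4 ketone A3.

- *Merits:* the step is convergent and intrinsically a cross-coupling; the C5 methoxy group directs the enolate carbon to C8a, so ring A regiochemistry is unambiguous.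
- *Weak points:* the C4 carbonyl has no counterpart in the target and must be removed by extra steps. The enantiopure, all-trans trisubstituted cyclobutanone A4 is itself a demanding target. Insertion into a simple α-aryl cyclobutanone lies at the edge of the known scope of aryne acyl-alkylation. C1 is reset by protonation after the fragmentation, so its configuration again rests on thermodynamics.
- *Comparison:* this road is as good or better in cross-selectivity and in the regiochemistry of ring A. The chosen plan sets against it the absence of a superfluous oxygen, far simpler precursors and a shorter route.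

**Alternative 3:** The cuts are C1–C2 and C3–C4. CsF triggers 1,4-elimination of the silyl ammonium salt A7 to the E-configured α-aryl o-quinodimethane, which adds endo to the menthyloxy butenolide A8 on the face away from the menthyloxy group and gives the all-cis lactone acetal A6.

- *Merits:* the facial control of this auxiliary in cycloadditions is well precedented; two C–C bonds and three stereocentres arise in one step; cross-selectivity and regiochemistry are intrinsic.
- *Weak points:* the endo adduct is 1,2-cis, so C2 must be epimerised afterwards. A8 carries the (1S,2R,5S) menthyl group, the less accessible enantiomeric series of this auxiliary. The lactone acetal has to be hydrolysed and reduced in separate operations. A7, a diarylmethyl silane next to a benzylic ammonium group on a fully substituted ring, needs a multi-step synthesis, and two benzyl ethers must be removed.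
- *Comparison:* in absolute stereocontrol this road stands on firmer precedent than the chosen plan. The chosen plan sets against it the step count, the absence of protecting groups, a recoverable diol that doubles as a resolving handle (diastereomers of 11 are separable), and a key step whose component reaction, the oxidative 8–8 dimerisation of 3,5-disubstituted 4-hydroxycinnamates, is known.

Key step: step 3

Assumption: anti-pentane-2,4-diol 1 (either enantiomer), Meldrum's acid 2, 5-bromovanillin 3 and 4-hydroxy-2,3-dimethoxybenzaldehyde 6 are taken as purchasable.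

Assumption: the diol enantiomer used in step 1 is taken to be the one that favours the (1R,2S) diastereomer 11. The sense of induction of a nine-membered radical combination cannot be predicted with confidence.

## Route

Step 1
Reactants: 1 anti-pentane-2,4-diol (the antipode that gives (1R,2S)-11 in step 3); 2 Meldrum's acid (2,2-dimethyl-1,3-dioxane-4,6-dione); 3 5-bromovanillin (3-bromo-4-hydroxy-5-methoxybenzaldehyde)
Product: 5 anti-4-hydroxypentan-2-yl (E)-3-(3-bromo-4-hydroxy-5-methoxyphenyl)prop-2-enoate, via diol hydrogen malonate 4 (not isolated)
Conditions: 1 (3 equiv), 2, toluene, 100 °C; then 3, pyridine, piperidine (cat.), 60 °C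
Reagents that add atoms: none
Why: Alcoholysis of Meldrum's acid by one of the two homotopic hydroxyl groups (diol in excess to suppress double acylation) should give the malonic half-ester 4, whose Knoevenagel–Doebner condensation with the unprotected 4-hydroxybenzaldehyde 3 proceeds with decarboxylation to the E-cinnamate; no stereocentre is formed or touched.

Step 2
Reactants: 5 anti-4-hydroxypentan-2-yl (E)-3-(3-bromo-4-hydroxy-5-methoxyphenyl)prop-2-enoate; 2 Meldrum's acid; 6 4-hydroxy-2,3-dimethoxybenzaldehyde
Product: 8 anti-pentane-2,4-diyl 2-[(E)-3-(3-bromo-4-hydroxy-5-methoxyphenyl)prop-2-enoate] 4-[(E)-3-(4-hydroxy-2,3-dimethoxyphenyl)prop-2-enoate], via hydrogen malonate 7 (not isolated)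
Conditions: 2 (1.3 equiv), toluene, 95 °C; then 6, pyridine, piperidine (cat.), 60 °C
Reagents that add atoms: none
Why: The same alcoholysis and Knoevenagel–Doebner sequence on the remaining secondary hydroxyl group; the phenol of 5 lies between bromine and methoxy and should be a much poorer nucleophile toward Meldrum's acid than the alcohol, and the condensation with 6 should give the second E-cinnamate without phenol protection.

Step 3
Reactants: 8 anti-pentane-2,4-diyl 2-[(E)-3-(3-bromo-4-hydroxy-5-methoxyphenyl)prop-2-enoate] 4-[(E)-3-(4-hydroxy-2,3-dimethoxyphenyl)prop-2-enoate]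
Product: 11 cyclic anti-pentane-2,4-diyl (1R,2S)-1-(3-bromo-4-hydroxy-5-methoxyphenyl)-7-hydroxy-5,6-dimethoxy-1,2-dihydronaphthalene-2,3-dicarboxylate, via bis-quinone methide 9 (not isolated), via arylidene quinone methide 10 (not isolated)
Conditions: FeCl3·6H2O (2.2 equiv), acetone–H2O, 0 °C to rt, slow addition of 8 (high dilution), under argon
Reagents that add atoms: none
Why: Proposed new method: FeCl3 takes one electron from each phenol of 8, and the two phenoxyl radicals, which carry spin on the α-carbons held side by side by the three-carbon tether, should combine to form C2–C3 and close the temporary nine-membered dilactone of bis-quinone methide 9 (a 9-membered closure by radical–radical combination). The ring A unit of 9, whose quinone methide carbon is hindered by the ortho methoxy group, should lose its α-proton to give the E-arylidene 10; C8a of the rearomatised ring A (para to the C6 methoxy group) then adds to the exocyclic carbon of the brominated guaiacyl quinone methide in a 6-exo-trig vinylogous Friedel–Crafts (1,6-) addition that forms C1–C8a and closes ring B. The closest known reaction type is the FeCl3 or Ag2O dimerisation of sinapate esters to trans-1-aryl-1,2-dihydronaphthalene-2,3-dicarboxylates, and a related known type is the diastereoselective oxidative coupling of two galloyl esters held on a chiral diol; using a diol tether to force a cross-coupling of two different hydroxycinnamates and to bias its facial course has not been shown. C2 is set in the radical combination, where the C2-symmetric tether can discriminate only between the two like-configured pairings (an unlike pairing would carry no induction, because the ring A α-centre is lost afterwards); C1 is set in the ring closure, in which the aryl group ends anti to the C2 carboxyl as in the untethered reaction, so that C1 follows C2. Cross- over homo-coupling is secured by the tether and high dilution; α,α-coupling is favoured by the bromine atom, which closes the free position next to the guaiacyl hydroxyl, and by the 13-membered ansa ring that coupling onto C8 of ring A would require; the direction of ring closure is secured by the same bromine atom, which makes the guaiacyl ring the poorer nucleophile and its quinone methide the better electrophile. Because 11 retains the chiral tether, any (1S,2R) diastereomer should be separable by chromatography or crystallisation before the tether is removed.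

Step 4
Reactants: 11 cyclic anti-pentane-2,4-diyl (1R,2S)-1-(3-bromo-4-hydroxy-5-methoxyphenyl)-7-hydroxy-5,6-dimethoxy-1,2-dihydronaphthalene-2,3-dicarboxylate
Product: 12 cyclic anti-pentane-2,4-diyl (1R,2S,3R)-7-hydroxy-1-(4-hydroxy-3-methoxyphenyl)-5,6-dimethoxy-1,2,3,4-tetrahydronaphthalene-2,3-dicarboxylate (1,2-trans and 2,3-cis)
Conditions: H2 (3 atm), 10% Pd/C, NaOAc (1.5 equiv), EtOAc–MeOH, rt
Reagents that add atoms: none
Why: Heterogeneous catalytic hydrogenation of the ester-conjugated trisubstituted C3=C4 bond is combined with hydrogenolysis of the aryl C–Br bond; NaOAc takes up HBr and is too weak a base to move the double bond. Hydrogen is expected on the face away from the dilactone bridge, giving the 2,3-cis fusion, but the C3 configuration is immaterial because step 5 equilibrates it; C1 and C2 are untouched.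

Step 5
Reactants: 12 cyclic anti-pentane-2,4-diyl (1R,2S,3R)-7-hydroxy-1-(4-hydroxy-3-methoxyphenyl)-5,6-dimethoxy-1,2,3,4-tetrahydronaphthalene-2,3-dicarboxylate
Product: 13 dimethyl (1R,2S,3S)-7-hydroxy-1-(4-hydroxy-3-methoxyphenyl)-5,6-dimethoxy-1,2,3,4-tetrahydronaphthalene-2,3-dicarboxylate
Conditions: NaOMe (5 equiv), MeOH, 50 °C, under argon; then AcOH
Reagents that add atoms: methanol, CO; sodium methoxide, [Na+].[O-]C
Why: Methoxide transesterification should open the strained nine-membered dilactone and release diol 1 for recovery; under the same conditions C2 and C3 equilibrate through their ester enolates to the all-equatorial trans,trans diester (thermodynamic epimerisation of a 1-aryltetralin-2,3-diester), steered by C1, which cannot be deprotonated.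

Step 6
Reactants: 13 dimethyl (1R,2S,3S)-7-hydroxy-1-(4-hydroxy-3-methoxyphenyl)-5,6-dimethoxy-1,2,3,4-tetrahydronaphthalene-2,3-dicarboxylate
Product: 14 [(1R,2S,3S)-7-hydroxy-1-(4-hydroxy-3-methoxyphenyl)-5,6-dimethoxy-1,2,3,4-tetrahydronaphthalene-2,3-diyl]dimethanol
Conditions: LiAlH4 (excess), THF, 0 °C to reflux; then dilute aq. HCl
Reagents that add atoms: none
Why: LiAlH4 reduction of both methyl esters to primary alcohols; the two phenols are only deprotonated (extra hydride is supplied for them) and no stereocentre is affected.

## Compound list

1 | anti-pentane-2,4-diol (one enantiomer; the diol unit, free or esterified, is drawn without stereodescriptors throughout) | CC(O)CC(C)O | starting material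
2 | Meldrum's acid (2,2-dimethyl-1,3-dioxane-4,6-dione) | CC1(C)OC(=O)CC(=O)O1 | starting material
3 | 5-bromovanillin (3-bromo-4-hydroxy-5-methoxybenzaldehyde) | COc1cc(C=O)cc(Br)c1O | starting material
4 | 3-[(anti-4-hydroxypentan-2-yl)oxy]-3-oxopropanoic acid | CC(O)CC(C)OC(=O)CC(=O)O | intermediate
5 | anti-4-hydroxypentan-2-yl (E)-3-(3-bromo-4-hydroxy-5-methoxyphenyl)prop-2-enoate | COc1cc(/C=C/C(=O)OC(C)CC(C)O)cc(Br)c1O | intermediate
6 | 4-hydroxy-2,3-dimethoxybenzaldehyde | COc1c(C=O)ccc(O)c1OC | starting material
7 | 3-{[anti-4-{[(E)-3-(3-bromo-4-hydroxy-5-methoxyphenyl)prop-2-enoyl]oxy}pentan-2-yl]oxy}-3-oxopropanoic acid | COc1cc(/C=C/C(=O)OC(C)CC(C)OC(=O)CC(=O)O)cc(Br)c1O | intermediate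
8 | anti-pentane-2,4-diyl 2-[(E)-3-(3-bromo-4-hydroxy-5-methoxyphenyl)prop-2-enoate] 4-[(E)-3-(4-hydroxy-2,3-dimethoxyphenyl)prop-2-enoate] | COc1cc(/C=C/C(=O)OC(C)CC(C)OC(=O)/C=C/c2ccc(O)c(OC)c2OC)cc(Br)c1O | intermediate
9 | 7-[(3-bromo-5-methoxy-4-oxocyclohexa-2,5-dien-1-ylidene)methyl]-8-[(2,3-dimethoxy-4-oxocyclohexa-2,5-dien-1-ylidene)methyl]-trans-2,4-dimethyl-1,5-dioxonane-6,9-dione (bis-quinone methide; ring carbon 7 configured as C2 of 11, ring carbon 8 and the exocyclic alkene geometries not defined) | COC1=CC(=C[C@@H]2C(=O)OC(C)CC(C)OC(=O)C2C=C2C=CC(=O)C(OC)=C2OC)C=C(Br)C1=O | intermediate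
10 | 7-[(3-bromo-5-methoxy-4-oxocyclohexa-2,5-dien-1-ylidene)methyl]-8-[(E)-(4-hydroxy-2,3-dimethoxyphenyl)methylidene]-trans-2,4-dimethyl-1,5-dioxonane-6,9-dione (ring carbon 7 configured as C2 of 11) | COC1=CC(=C[C@@H]2C(=O)OC(C)CC(C)OC(=O)/C2=C/c2ccc(O)c(OC)c2OC)C=C(Br)C1=O | intermediate
11 | cyclic anti-pentane-2,4-diyl (1R,2S)-1-(3-bromo-4-hydroxy-5-methoxyphenyl)-7-hydroxy-5,6-dimethoxy-1,2-dihydronaphthalene-2,3-dicarboxylate (C1 aryl and C2 carboxyl trans) | COc1cc([C@@H]2c3cc(O)c(OC)c(OC)c3C=C3C(=O)OC(C)CC(C)OC(=O)[C@@H]23)cc(Br)c1O | intermediate
12 | cyclic anti-pentane-2,4-diyl (1R,2S,3R)-7-hydroxy-1-(4-hydroxy-3-methoxyphenyl)-5,6-dimethoxy-1,2,3,4-tetrahydronaphthalene-2,3-dicarboxylate (1,2-trans, 2,3-cis) | COc1cc([C@@H]2c3cc(O)c(OC)c(OC)c3C[C@H]3C(=O)OC(C)CC(C)OC(=O)[C@@H]23)ccc1O | intermediate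
13 | dimethyl (1R,2S,3S)-7-hydroxy-1-(4-hydroxy-3-methoxyphenyl)-5,6-dimethoxy-1,2,3,4-tetrahydronaphthalene-2,3-dicarboxylate (trans,trans) | COc1cc([C@@H]2c3cc(O)c(OC)c(OC)c3C[C@H](C(=O)OC)[C@H]2C(=O)OC)ccc1O | intermediate
14 | [(1R,2S,3S)-7-hydroxy-1-(4-hydroxy-3-methoxyphenyl)-5,6-dimethoxy-1,2,3,4-tetrahydronaphthalene-2,3-diyl]dimethanol | COc1cc([C@@H]2c3cc(O)c(OC)c(OC)c3C[C@H](CO)[C@H]2CO)ccc1O | target

## Step count and risks

Total step count: 6. Longest linear sequence: 6 steps (from diol 1; aldehydes 3 and 6 enter in steps 1 and 2).

**Step 3 (key step, proposed new method).** Four things are most likely to go wrong: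

- coupling of an α-carbon to the free ring position next to the ring A hydroxyl, or intermolecular coupling to oligomers, instead of the nine-membered α,α-closure, because that closure is a strained medium-ring formation;
- poor facial selectivity in the radical combination, because only a like pairing transmits the chirality of the tether;
- ring closure in the wrong direction, or stalling after both quinone methides have tautomerised, if the guaiacyl unit loses its α-proton first;
- over-oxidation of the phenolic product.

Fallback (known chemistry; sets out from 6 and comes back at 14): ring B would be built by the lactone aldol and Friedel–Crafts sequence that is standard for 1-aryltetralin lignans.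
- Aldehyde 6 would be benzylated (BnBr, K2CO3, DMF) to 4-(benzyloxy)-2,3-dimethoxybenzaldehyde F1.
- Stobbe condensation with dimethyl succinate (NaOMe, MeOH, reflux) would give (E)-4-[4-(benzyloxy)-2,3-dimethoxyphenyl]-3-(methoxycarbonyl)but-3-enoic acid F2.
- Asymmetric hydrogenation with a cationic rhodium bisphosphine catalyst such as [Rh(cod)(Me-DuPhos)]BF4 (ligand enantiomer chosen for the S acid) would give (S)-4-[4-(benzyloxy)-2,3-dimethoxyphenyl]-3-(methoxycarbonyl)butanoic acid F3 and set C3.
- Chemoselective reduction of the ester in the potassium salt (Ca(BH4)2 from CaCl2 and NaBH4, EtOH) and acidification would give (S)-4-[4-(benzyloxy)-2,3-dimethoxybenzyl]dihydrofuran-2(3H)-one F4.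
- Its lithium enolate (LiN(iPr)2, THF, −78 °C) would add to purchased 4-(benzyloxy)-3-methoxybenzaldehyde anti to the benzyl group, giving the trans aldol (3R,4S)-3-{[4-(benzyloxy)-3-methoxyphenyl](hydroxy)methyl}-4-[4-(benzyloxy)-2,3-dimethoxybenzyl]dihydrofuran-2(3H)-one F5 (carbinol epimers) and setting C2.
- TFA in CH2Cl2 would ionise the carbinol, and ring A would close ring B through C8a, its only free ortho position and para to the C6 methoxy group. This gives the trans,trans tetralin lactone, the C9 to C10 lactone of (1R,2S,3S)-7-(benzyloxy)-1-[4-(benzyloxy)-3-methoxyphenyl]-3-(hydroxymethyl)-5,6-dimethoxy-1,2,3,4-tetrahydronaphthalene-2-carboxylic acid F6, and sets C1.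
- LiAlH4 would give the dibenzyl diol [(1R,2S,3S)-7-(benzyloxy)-1-[4-(benzyloxy)-3-methoxyphenyl]-5,6-dimethoxy-1,2,3,4-tetrahydronaphthalene-2,3-diyl]dimethanol F7, and H2 with 10% Pd/C would give 14.

**Step 2.** Most likely to go wrong: acylation of the phenol of 5 by Meldrum's acid in competition with the hindered secondary alcohol, or sluggish condensation of the ortho-methoxy aldehyde 6, leaving mixtures of half-esters.

Fallback (sets out from 6 and 5 and comes back at 8): the ring A cinnamate is made separately and attached by conventional esterification with masked phenols.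
- Aldehyde 6 would be condensed with malonic acid (pyridine, piperidine, Knoevenagel–Doebner) to (E)-3-(4-hydroxy-2,3-dimethoxyphenyl)prop-2-enoic acid F8.
- Acetylation (Ac2O, pyridine) would give (E)-3-(4-acetoxy-2,3-dimethoxyphenyl)prop-2-enoic acid F9.
- The phenol of 5 would be acetylated selectively (Ac2O, aq. NaOH, 0 °C) to anti-4-hydroxypentan-2-yl (E)-3-(4-acetoxy-3-bromo-5-methoxyphenyl)prop-2-enoate F10.
- Steglich esterification of F10 with F9 (EDC·HCl, DMAP, CH2Cl2) would give the diacetate of 8, anti-pentane-2,4-diyl 2-[(E)-3-(4-acetoxy-3-bromo-5-methoxyphenyl)prop-2-enoate] 4-[(E)-3-(4-acetoxy-2,3-dimethoxyphenyl)prop-2-enoate] F11.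
- Pyrrolidine in CH2Cl2 would cleave both aryl acetates and give 8.

**Step 4.** Most likely to go wrong: incomplete saturation of the hindered C3=C4 bond inside the bridged ring while the C–Br bond is already cleaved, or migration of the double bond on the catalyst toward C1–C2 with loss of C1.

Fallback (sets out from 11 and comes back at 13): the alkene is reduced by electron transfer instead of on a metal surface.
- 11 would be treated with Mg turnings in MeOH (conjugate reduction of the β-aryl acrylate).
- NaOMe would then be added to complete methanolysis and equilibration, giving dimethyl (1R,2S,3S)-1-(3-bromo-4-hydroxy-5-methoxyphenyl)-7-hydroxy-5,6-dimethoxy-1,2,3,4-tetrahydronaphthalene-2,3-dicarboxylate F12.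
- Transfer hydrogenolysis (HCO2NH4, 10% Pd/C, MeOH) would remove bromine and give 13.

**Step 5.** Most likely to go wrong: slow methanolysis of the two secondary esters while the substrate is a bis-phenoxide, with side reactions of the phenoxide para to C1 (retro-1,6-addition through a quinone methide, which would erode C1, or air oxidation).

Fallback (sets out from 12 and comes back at 13): tether cleavage and epimerisation are separated.
- 12 would be cleaved under acid (HCl in MeOH, reflux; Fischer transesterification with no phenoxide present) to the 2,3-cis diester, dimethyl (1R,2S,3R)-7-hydroxy-1-(4-hydroxy-3-methoxyphenyl)-5,6-dimethoxy-1,2,3,4-tetrahydronaphthalene-2,3-dicarboxylate F13.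
- F13 would then be epimerised at C3 with DBU in toluene to give 13.

## Further compounds

F1 | step 3 | 4-(benzyloxy)-2,3-dimethoxybenzaldehyde | COc1c(C=O)ccc(OCc2ccccc2)c1OC
F2 | step 3 | (E)-4-[4-(benzyloxy)-2,3-dimethoxyphenyl]-3-(methoxycarbonyl)but-3-enoic acid | COC(=O)/C(CC(=O)O)=C/c1ccc(OCc2ccccc2)c(OC)c1OC
F3 | step 3 | (S)-4-[4-(benzyloxy)-2,3-dimethoxyphenyl]-3-(methoxycarbonyl)butanoic acid | COC(=O)[C@H](CC(=O)O)Cc1ccc(OCc2ccccc2)c(OC)c1OC
F4 | step 3 | (S)-4-[4-(benzyloxy)-2,3-dimethoxybenzyl]dihydrofuran-2(3H)-one | O=C1C[C@H](Cc2ccc(OCc3ccccc3)c(OC)c2OC)CO1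
F5 | step 3 | (3R,4S)-3-{[4-(benzyloxy)-3-methoxyphenyl](hydroxy)methyl}-4-[4-(benzyloxy)-2,3-dimethoxybenzyl]dihydrofuran-2(3H)-one (3,4-trans, carbinol epimers) | O=C1[C@@H](C(O)c2ccc(OCc3ccccc3)c(OC)c2)[C@H](Cc2ccc(OCc3ccccc3)c(OC)c2OC)CO1
F6 | step 3 | C9 to C10 lactone of (1R,2S,3S)-7-(benzyloxy)-1-[4-(benzyloxy)-3-methoxyphenyl]-3-(hydroxymethyl)-5,6-dimethoxy-1,2,3,4-tetrahydronaphthalene-2-carboxylic acid (trans,trans) | COc1cc([C@@H]2c3cc(OCc4ccccc4)c(OC)c(OC)c3C[C@@H]3COC(=O)[C@@H]23)ccc1OCc1ccccc1
F7 | step 3 | [(1R,2S,3S)-7-(benzyloxy)-1-[4-(benzyloxy)-3-methoxyphenyl]-5,6-dimethoxy-1,2,3,4-tetrahydronaphthalene-2,3-diyl]dimethanol | COc1cc([C@@H]2c3cc(OCc4ccccc4)c(OC)c(OC)c3C[C@H](CO)[C@H]2CO)ccc1OCc1ccccc1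
F8 | step 2 | (E)-3-(4-hydroxy-2,3-dimethoxyphenyl)prop-2-enoic acid | COc1c(/C=C/C(=O)O)ccc(O)c1OC
F9 | step 2 | (E)-3-(4-acetoxy-2,3-dimethoxyphenyl)prop-2-enoic acid | COc1c(/C=C/C(=O)O)ccc(OC(C)=O)c1OC
F10 | step 2 | anti-4-hydroxypentan-2-yl (E)-3-(4-acetoxy-3-bromo-5-methoxyphenyl)prop-2-enoate | COc1cc(/C=C/C(=O)OC(C)CC(C)O)cc(Br)c1OC(C)=O
F11 | step 2 | anti-pentane-2,4-diyl 2-[(E)-3-(4-acetoxy-3-bromo-5-methoxyphenyl)prop-2-enoate] 4-[(E)-3-(4-acetoxy-2,3-dimethoxyphenyl)prop-2-enoate] | COc1cc(/C=C/C(=O)OC(C)CC(C)OC(=O)/C=C/c2ccc(OC(C)=O)c(OC)c2OC)cc(Br)c1OC(C)=O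
F12 | step 4 | dimethyl (1R,2S,3S)-1-(3-bromo-4-hydroxy-5-methoxyphenyl)-7-hydroxy-5,6-dimethoxy-1,2,3,4-tetrahydronaphthalene-2,3-dicarboxylate | COc1cc([C@@H]2c3cc(O)c(OC)c(OC)c3C[C@H](C(=O)OC)[C@H]2C(=O)OC)cc(Br)c1O
F13 | step 5 | dimethyl (1R,2S,3R)-7-hydroxy-1-(4-hydroxy-3-methoxyphenyl)-5,6-dimethoxy-1,2,3,4-tetrahydronaphthalene-2,3-dicarboxylate (1,2-trans, 2,3-cis) | COc1cc([C@@H]2c3cc(O)c(OC)c(OC)c3C[C@@H](C(=O)OC)[C@H]2C(=O)OC)ccc1O
A1 | alternative 1 | 8-bromo tetralin with free C10 hydroxyl: C7 and guaiacyl benzyl ethers, C9 triisopropylsilyl ether, trans,trans | COc1cc([C@@H]2c3c(Br)c(OCc4ccccc4)c(OC)c(OC)c3C[C@H](CO)[C@H]2CO[Si](C(C)C)(C(C)C)C(C)C)ccc1OCc1ccccc1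
A2 | alternative 1 | 3-[1-(4-benzyloxy-3-methoxyphenyl)-1-(3-benzyloxy-2-bromo-4,5-dimethoxyphenyl)-3-(triisopropylsilyloxy)propan-2-yl]oxetane, C1 and C2 configured as in A1 | COc1cc([C@H](c2cc(OC)c(OC)c(OCc3ccccc3)c2Br)[C@H](CO[Si](C(C)C)(C(C)C)C(C)C)C2COC2)ccc1OCc1ccccc1
A3 | alternative 2 | C4-keto tetralin: 7-benzyloxy-1-(4-benzyloxy-3-methoxyphenyl)-2,3-bis(benzyloxymethyl)-5,6-dimethoxy-2,3-dihydronaphthalen-4(1H)-one, trans,trans | COc1cc([C@@H]2c3cc(OCc4ccccc4)c(OC)c(OC)c3C(=O)[C@H](COCc3ccccc3)[C@H]2COCc2ccccc2)ccc1OCc1ccccc1
A4 | alternative 2 | all-trans 2-(4-benzyloxy-3-methoxyphenyl)-3,4-bis(benzyloxymethyl)cyclobutan-1-one | O=C1[C@@H](c2ccc(OCc3ccccc3)c(OC)c2)[C@H](COCc2ccccc2)[C@H]1COCc1ccccc1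
A5 | alternative 2 | 5-(benzyloxy)-3,4-dimethoxy-2-(trimethylsilyl)phenyl trifluoromethanesulfonate | COc1c([Si](C)(C)C)c(OS(=O)(=O)C(F)(F)F)cc(OCc2ccccc2)c1OC
A6 | alternative 3 | all-cis menthyloxy lactone acetal cycloadduct | COc1cc([C@@H]2c3cc(OCc4ccccc4)c(OC)c(OC)c3C[C@@H]3[C@@H](O[C@H]4C[C@@H](C)CC[C@@H]4C(C)C)OC(=O)[C@H]23)ccc1OCc1ccccc1
A7 | alternative 3 | {4-(benzyloxy)-2-[(4-benzyloxy-3-methoxyphenyl)(trimethylsilyl)methyl]-5,6-dimethoxyphenyl}methyl-trimethylammonium iodide | COc1cc(C(c2cc(OCc3ccccc3)c(OC)c(OC)c2C[N+](C)(C)C)[Si](C)(C)C)ccc1OCc1ccccc1.[I-]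
A8 | alternative 3 | (5S)-5-[(1S,2R,5S)-menthyloxy]furan-2(5H)-one | O=C1C=C[C@@H](O[C@H]2C[C@@H](C)CC[C@@H]2C(C)C)O1
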